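**Zero of the scale.** If the two mirror-image substrates react at equal rates, the products form in a ratio of one and their excess is zero. Any lead is measured from that point by the selectivity factor s, the rate for the left-handed substrate over that for the right-handed at equal amounts; at low conversion the excess is s less one over s plus one. Both mirror images meet the same catalyst, partner and protic impurity, so s should follow the temperature and not these charges, and temperature is what separates north-east from west.

| flask | left-handed substrate | right-handed substrate | partner | protic impurity | catalyst | temperature | remark | time |
|---|---|---|---|---|---|---|---|---|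
| Monday's | 0.50 M | 0.50 M | 2 M | 0.50 M | 170 mM | 9 °C | run made earlier |  |
| Saturday's | 1 M | 1 M | 2 M | 0.50 M | 85 mM | 17 °C | run made earlier |  |
| north-east | 1.0 M | 1.0 M | 2.00 M | 0.500 M | 170 mM | 5 °C |  | 4.0 d |
| west | 1.0 M | 1.0 M | 2.00 M | 0.500 M | 170 mM | 20 °C |  | 4.0 d |

Monday's run (percent of the left-handed substrate and right-handed substrate together charged)

| time / d | left-handed product / % | right-handed product / % | left-handed substrate / % |
|---|---|---|---|
| 0.250 | 2.0 | 0.9 | 48.5 |
| 0.417 | 1.7 | 0 | 48.1 |
| 0.625 | 3.1 | 0.4 | 47.7 |
| 0.833 | 4.3 | 0 | 46.7 |
| 1.25 | 5.0 | 0.7 | 45.5 |
| 2.00 | 6.2 | 1.1 | 43.7 |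
| 3.00 | 8.6 | 1.1 | 42.2 |

Saturday's run (percent of the left-handed substrate and right-handed substrate together charged)

| time / h | left-handed product / % | right-handed product / % | left-handed substrate / % |
|---|---|---|---|
| 8.00 | 0.7 | 0 | 48.3 |
| 15.0 | 2.6 | 0.5 | 48.7 |
| 30.0 | 3.9 | 0.7 | 46.1 |
| 40.0 | 3.8 | 0.9 | 44.9 |

(scatter of a reading: 0.5 percentage points)

* the flask that comes out highest in excess of left-handed product over right-handed product, or "all alike" when all lie within 1.5 percentage points (north-east / west / all alike)
* excess of left-handed product over right-handed product at the end, north-east
* excess of left-handed product over right-handed product at the end, west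

- catalyst is single-handed; left-handed substrate and right-handed substrate are mirror images of each other, charged as a racemate, each of them at the stated concentration
- what was read earlier has a scatter of 0.5 percentage points, one standard deviation
- an excess is below zero if the other one leads

**Reading s.** Over the 11 readings of both runs, the left-handed product sums to 41.9% and the right-handed to 6.30%, so the pooled selectivity factor reads 6.65, an excess of 73.9%. The small sum carries a scatter of 1.7 percentage points, and two standard deviations stretch s from 4.36 to 14.0, an excess from 62.7% to 86.7%. Monday's colder run alone reads 7.36, above Saturday's 5.24, but both lie inside that range.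

**The decision.** This reckoning holds 73.9% with that range for both flasks, so it gives them no lead over each other, which is under the margin of 1.5 points, and it answers all alike, with the charges left as written. The forecast gives north-east, with 75% (66% to 84%) there and 63% (50% to 73%) in west, on the view that “Selectivity seems to fall as temperature rises”, where this reckoning draws no slope.

**The result.** North-east gives 86.2% and west 78.5%, so north-east leads by 7.7 points, more than the margin, against the all alike of this reckoning.

    partner + catalyst + left-handed substrate → catalyst + left-handed product (k = 1.40 × 10⁻⁵ /M²/s, Ea = 65.0 kJ/mol)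
    partner + catalyst + right-handed substrate → catalyst + right-handed product (k = 1.40 × 10⁻⁶ /M²/s, Ea = 82.0 kJ/mol)
    catalyst ⇌ dormant form (K = 1.70, k = 3.30 × 10⁻⁵ /s, Ea = 99.0 kJ/mol, ΔH = −26.0 kJ/mol)
    partner + protic impurity → quenched reagent (k = 1.20 × 10⁻⁴ /M/s, Ea = 71.0 kJ/mol)
    (constants at 20 °C)

**Back to s.** In north-east at 4.00 d, the half-life of the left-handed substrate by its own step is 28 d, far longer than the 4.0 d run, and 84% of its charge remains. The products there stand in a ratio of 13.5, above 6.65 and inside the range that ends at 14.0.

**A neighbour.** The neighbour of north-east with [protic impurity] = 0.30 M keeps the temperature, so 6.65 carries over unchanged, with 73.9% and the range up to 86.7%. The computed flask gives 86.0%, with a product ratio of 13.3.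

(The runs stem from a simulated flask for substances that don't exist; the scatter is artificial.)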